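**Retrosynthetic overview**

1. The strategy rests on the C3–C1' bond: ring B sits on C3 of the pyranone ring C and not on C2, and it carries oxygen donors ortho (C2') and para (C4') to C1'. It is therefore cut back by a reverse 1,2-aryl shift (C3–C1') and opening of O1–C2 to a 2'-hydroxychalcone with ring B on the beta carbon.
2. Chalcone 10 comes from a Claisen–Schmidt condensation of ring A ketone 9 (from 2,4,6-trihydroxyacetophenone) with ring B aldehyde 7.
3. Aldehyde 7 comes from a B-alkyl Suzuki–Miyaura coupling of aryl iodide 4 with hydroborated 2-methylbut-3-en-2-ol, which delivers the side chain at its final oxidation level. Iodide 4 comes from C3 iodination and O-benzylation of 2-hydroxy-4,5-dimethoxybenzaldehyde.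
4. Rings A and B are bought. Ring C is the only ring formed (step 6). The three benzyl ethers fall last by neutral hydrogenolysis.

Key step: step 6

Remark: the target has no stereocenter, so the route only sets the (E) geometry of chalcone 10; acetal 11 forms as a racemate and its stereocenter is lost on ring closure.

**Route**

Step 1
Reactants: 1 2-hydroxy-4,5-dimethoxybenzaldehyde
Product: 2 2-hydroxy-3-iodo-4,5-dimethoxybenzaldehyde
Conditions: NIS (1.05 equiv), TFA (cat.), MeCN, 0 °C to rt
Reagents that add atoms: N-iodosuccinimide, O=C1CCC(=O)N1I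
Why: Electrophilic aromatic iodination (SEAr) should go to C3, which is ortho to the free hydroxyl and to the C4 methoxy group and meta to the formyl group, whereas C6, the only other free position, is ortho to the formyl group and activated by one methoxy group only.

Step 2
Reactants: 2 2-hydroxy-3-iodo-4,5-dimethoxybenzaldehyde; 3 benzyl bromide
Product: 4 2-(benzyloxy)-3-iodo-4,5-dimethoxybenzaldehyde
Conditions: BnBr (1.2 equiv), K2CO3, DMF, 50 °C
Reagents that add atoms: benzyl bromide 3, BrCc1ccccc1
Why: Williamson ether synthesis on a phenol made acidic by the ortho formyl group, under conditions to which the aryl iodide and the aldehyde are inert.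

Step 3
Reactants: 4 2-(benzyloxy)-3-iodo-4,5-dimethoxybenzaldehyde; 5 2-methylbut-3-en-2-ol
Product: 7 2-(benzyloxy)-3-(3-hydroxy-3-methylbutyl)-4,5-dimethoxybenzaldehyde, via B-alkyl-9-BBN borane 6 (not isolated)
Conditions: 5 (2.0 equiv), 9-BBN-H (1.9 equiv), THF, 0 °C to rt; then 3 M aq K3PO4, 4, Pd(OAc)2 (5 mol%), SPhos (10 mol%), 60 °C
Reagents that add atoms: 2-methylbut-3-en-2-ol 5, C=CC(C)(C)O
Why: Anti-Markovnikov hydroboration of the monosubstituted alkene by 9-BBN-H followed by B-alkyl Suzuki–Miyaura coupling with the aryl iodide, in which the excess of alkene and the aqueous base leave no B–H bond to reduce the aldehyde and the bulky electron-rich SPhos ligand favours reductive elimination at the di-ortho-substituted carbon over beta-hydride elimination.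

Step 4
Reactants: 8 2,4,6-trihydroxyacetophenone; 3 benzyl bromide
Product: 9 1-[2,4-bis(benzyloxy)-6-hydroxyphenyl]ethan-1-one
Conditions: BnBr (2.05 equiv), K2CO3 (2.2 equiv), DMF, rt
Reagents that add atoms: benzyl bromide 3, BrCc1ccccc1
Why: Williamson etherification in which the hydroxyl hydrogen-bonded to the acetyl carbonyl is the least nucleophilic, so two equivalents of benzyl bromide should take the hydroxyl at C4 and one of the two equivalent ortho hydroxyls.

Step 5
Reactants: 7 2-(benzyloxy)-3-(3-hydroxy-3-methylbutyl)-4,5-dimethoxybenzaldehyde; 9 1-[2,4-bis(benzyloxy)-6-hydroxyphenyl]ethan-1-one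
Product: 10 (E)-1-[2,4-bis(benzyloxy)-6-hydroxyphenyl]-3-[2-(benzyloxy)-3-(3-hydroxy-3-methylbutyl)-4,5-dimethoxyphenyl]prop-2-en-1-one
Conditions: KOH (50% aq), EtOH–THF, rt; AcOH to pH 6 at 0 °C
Reagents that add atoms: none
Why: Claisen–Schmidt (crossed aldol) condensation of the ketone enolate with a non-enolisable aldehyde, with E1cB loss of water giving the conjugated (E)-enone as the thermodynamic isomer, while the phenolate does not close to the flavanone under strong base and the tertiary alcohol and benzyl ethers are inert.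

Step 6
Reactants: 10 (E)-1-[2,4-bis(benzyloxy)-6-hydroxyphenyl]-3-[2-(benzyloxy)-3-(3-hydroxy-3-methylbutyl)-4,5-dimethoxyphenyl]prop-2-en-1-one
Product: 12 5,7-bis(benzyloxy)-3-[2-(benzyloxy)-3-(3-hydroxy-3-methylbutyl)-4,5-dimethoxyphenyl]-4H-chromen-4-one, via dimethyl acetal 11 (not isolated)
Conditions: Tl(NO3)3·3H2O (1.1 equiv), MeOH–HC(OMe)3 (3:1), rt; filter off TlNO3; then 1 M aq HCl, 45 °C
Reagents that add atoms: none
Why: Tl(NO3)3 adds across the enone (thallium to the alpha carbon, methoxide to the benzylic beta carbon), and heterolysis of the weak C–Tl bond with loss of monovalent thallium is assisted by ring B, which bridges as a phenonium ion and ends on the alpha carbon (new C3–C1' bond) while the beta carbon is trapped by methanol as dimethyl acetal 11. This is the known oxidative 1,2-aryl rearrangement of 2'-hydroxychalcones to isoflavones with trivalent thallium, applied here to a new substrate. On acidification the acetal ionises to an oxocarbenium ion that is captured by the chelated ring A phenol (new O1–C2 bond, 6-exo-trig on the C=O+ unit, closing ring C), and loss of the second methanol across C2–C3 gives the chromone. No stereocenter remains, because the alpha stereocenter of racemic 11 becomes the sp2 carbon C3. The step needs aryl migration over hydride or acyl shift and attack of thallium on the alkene instead of on the arenes; the oxygen donors at C2' and C4', ortho and para to the migrating carbon C1', secure the first, and the chelated hydroxyl and acyl group on ring A help the second. The acetal ionises far more readily than the tertiary alcohol, so closure in dilute acid at 45 °C should leave the side chain and the benzyl ethers intact.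

Step 7
Reactants: 12 5,7-bis(benzyloxy)-3-[2-(benzyloxy)-3-(3-hydroxy-3-methylbutyl)-4,5-dimethoxyphenyl]-4H-chromen-4-one
Product: 13 5,7-dihydroxy-3-[2-hydroxy-3-(3-hydroxy-3-methylbutyl)-4,5-dimethoxyphenyl]-4H-chromen-4-one
Conditions: H2 (1 atm), 10% Pd/C, EtOAc–MeOH, rt
Reagents that add atoms: none
Why: Heterogeneous hydrogenolysis of aryl benzyl ethers over palladium on carbon under neutral conditions should be much faster than saturation of the vinylogous-ester C2=C3 bond of the chromone, is stopped after uptake of three equivalents of hydrogen, and exposes the tertiary alcohol to no acid that could close it onto the new C2' hydroxyl as a chroman.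

**Compound list**

1 | 2-hydroxy-4,5-dimethoxybenzaldehyde | COc1cc(O)c(C=O)cc1OC | starting material
2 | 2-hydroxy-3-iodo-4,5-dimethoxybenzaldehyde | COc1cc(C=O)c(O)c(I)c1OC | intermediate
3 | benzyl bromide | BrCc1ccccc1 | starting material
4 | 2-(benzyloxy)-3-iodo-4,5-dimethoxybenzaldehyde | COc1cc(C=O)c(OCc2ccccc2)c(I)c1OC | intermediate
5 | 2-methylbut-3-en-2-ol | C=CC(C)(C)O | starting material
6 | 4-(9-borabicyclo[3.3.1]nonan-9-yl)-2-methylbutan-2-ol | CC(C)(O)CCB1C2CCCC1CCC2 | intermediate (not isolated)
7 | 2-(benzyloxy)-3-(3-hydroxy-3-methylbutyl)-4,5-dimethoxybenzaldehyde | COc1cc(C=O)c(OCc2ccccc2)c(CCC(C)(C)O)c1OC | intermediate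
8 | 2,4,6-trihydroxyacetophenone | CC(=O)c1c(O)cc(O)cc1O | starting material
9 | 1-[2,4-bis(benzyloxy)-6-hydroxyphenyl]ethan-1-one | CC(=O)c1c(O)cc(OCc2ccccc2)cc1OCc1ccccc1 | intermediate
10 | (E)-1-[2,4-bis(benzyloxy)-6-hydroxyphenyl]-3-[2-(benzyloxy)-3-(3-hydroxy-3-methylbutyl)-4,5-dimethoxyphenyl]prop-2-en-1-one | O=C(/C=C/c1cc(OC)c(OC)c(CCC(C)(C)O)c1OCc1ccccc1)c1c(O)cc(OCc2ccccc2)cc1OCc1ccccc1 | intermediate
11 | 1-[2,4-bis(benzyloxy)-6-hydroxyphenyl]-2-[2-(benzyloxy)-3-(3-hydroxy-3-methylbutyl)-4,5-dimethoxyphenyl]-3,3-dimethoxypropan-1-one (racemic) | COC(OC)C(C(=O)c1c(O)cc(OCc2ccccc2)cc1OCc1ccccc1)c1cc(OC)c(OC)c(CCC(C)(C)O)c1OCc1ccccc1 | intermediate (not isolated)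
12 | 5,7-bis(benzyloxy)-3-[2-(benzyloxy)-3-(3-hydroxy-3-methylbutyl)-4,5-dimethoxyphenyl]-4H-chromen-4-one | COc1cc(-c2coc3cc(OCc4ccccc4)cc(OCc4ccccc4)c3c2=O)c(OCc2ccccc2)c(CCC(C)(C)O)c1OC | intermediate
13 | 5,7-dihydroxy-3-[2-hydroxy-3-(3-hydroxy-3-methylbutyl)-4,5-dimethoxyphenyl]-4H-chromen-4-one | COc1cc(-c2coc3cc(O)cc(O)c3c2=O)c(O)c(CCC(C)(C)O)c1OC | target

**Step count and risks**

Total step count: 7. Longest linear sequence: 6 steps (steps 1, 2, 3, 5, 6, 7).

Steps most likely to fail:

Step 6. The tertiary alcohol may ionise in the nitric acid/methanol medium or during the acid closure and be lost as a methyl ether or an alkene. The very electron-rich ring B may also be oxidised by thallium before the enone is oxythallated.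

The fallback puts the side chain on after ring C is built. It sets out from aldehyde 4 and ketone 9 and comes back to the route at target 13.
- Condensation of 4 with 9 (KOH, EtOH–THF) should give (E)-1-[2,4-bis(benzyloxy)-6-hydroxyphenyl]-3-[2-(benzyloxy)-3-iodo-4,5-dimethoxyphenyl]prop-2-en-1-one F1.
- Tl(NO3)3 in MeOH–HC(OMe)3 should rearrange F1, whose ring B is less electron-rich, to 1-[2,4-bis(benzyloxy)-6-hydroxyphenyl]-2-[2-(benzyloxy)-3-iodo-4,5-dimethoxyphenyl]-3,3-dimethoxypropan-1-one F2.
- Hot methanolic HCl can then be used freely, since no acid-labile group is present, to close F2 to 5,7-bis(benzyloxy)-3-[2-(benzyloxy)-3-iodo-4,5-dimethoxyphenyl]-4H-chromen-4-one F3.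
- Sonogashira coupling of F3 with 2-methylbut-3-yn-2-ol (PdCl2(PPh3)2, CuI, Et3N, DMF, 60 °C) should give 5,7-bis(benzyloxy)-3-[2-(benzyloxy)-3-(3-hydroxy-3-methylbut-1-yn-1-yl)-4,5-dimethoxyphenyl]-4H-chromen-4-one F4.
- Hydrogen over Pd/C should then saturate the alkyne and cleave the three benzyl ethers in one operation to give 13.

Step 3. Transmetalation of the alkylborane onto the di-ortho-substituted arylpalladium iodide may be slow, so that protodeiodination or beta-hydride elimination competes. Boron species may also reduce the aldehyde by hydride transfer.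

The fallback replaces the sp3–sp2 coupling by a Heck reaction and a separate alkene reduction. It sets out from iodide 4 and comes back at aldehyde 7.
- Heck coupling of 4 with 2-methylbut-3-en-2-ol 5 (Pd(OAc)2, Bu4NCl, NaHCO3, DMF, 80 °C) should give (E)-2-(benzyloxy)-3-(3-hydroxy-3-methylbut-1-en-1-yl)-4,5-dimethoxybenzaldehyde F5.
- Diimide, generated from dipotassium azodicarboxylate and AcOH in MeOH at rt, should saturate the alkene of F5 without touching the aldehyde or the benzyl ether and give 7.

Step 4. Alkylation may not stop cleanly at the bis-ether: the chelated hydroxyl may also be benzylated while mono-ether remains, giving a mixture of ethers.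

The fallback over-alkylates on purpose and then removes one group under chelation control. It sets out from 8 and comes back at ketone 9.
- Exhaustive benzylation of 8 (BnBr in excess, K2CO3, DMF, 80 °C) should give 1-[2,4,6-tris(benzyloxy)phenyl]ethan-1-one F6.
- MgBr2·OEt2 in toluene–ether at reflux, which complexes the carbonyl oxygen and the ortho ether oxygen, should cleave only one ortho benzyl ether of F6 and give 9.

**Further compounds**

F1 | step 6 | (E)-1-[2,4-bis(benzyloxy)-6-hydroxyphenyl]-3-[2-(benzyloxy)-3-iodo-4,5-dimethoxyphenyl]prop-2-en-1-one | O=C(/C=C/c1cc(OC)c(OC)c(I)c1OCc1ccccc1)c1c(O)cc(OCc2ccccc2)cc1OCc1ccccc1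
F2 | step 6 | 1-[2,4-bis(benzyloxy)-6-hydroxyphenyl]-2-[2-(benzyloxy)-3-iodo-4,5-dimethoxyphenyl]-3,3-dimethoxypropan-1-one (racemic) | COC(OC)C(C(=O)c1c(O)cc(OCc2ccccc2)cc1OCc1ccccc1)c1cc(OC)c(OC)c(I)c1OCc1ccccc1
F3 | step 6 | 5,7-bis(benzyloxy)-3-[2-(benzyloxy)-3-iodo-4,5-dimethoxyphenyl]-4H-chromen-4-one | COc1cc(-c2coc3cc(OCc4ccccc4)cc(OCc4ccccc4)c3c2=O)c(OCc2ccccc2)c(I)c1OC
F4 | step 6 | 5,7-bis(benzyloxy)-3-[2-(benzyloxy)-3-(3-hydroxy-3-methylbut-1-yn-1-yl)-4,5-dimethoxyphenyl]-4H-chromen-4-one | COc1cc(-c2coc3cc(OCc4ccccc4)cc(OCc4ccccc4)c3c2=O)c(OCc2ccccc2)c(C#CC(C)(C)O)c1OC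
F5 | step 3 | (E)-2-(benzyloxy)-3-(3-hydroxy-3-methylbut-1-en-1-yl)-4,5-dimethoxybenzaldehyde | COc1cc(C=O)c(OCc2ccccc2)c(/C=C/C(C)(C)O)c1OC
F6 | step 4 | 1-[2,4,6-tris(benzyloxy)phenyl]ethan-1-one | CC(=O)c1c(OCc2ccccc2)cc(OCc2ccccc2)cc1OCc1ccccc1
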